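## The problem

Compound 21, 3,4,5-tribromo-2-(3,5-dibromo-2-hydroxyphenoxy)phenol, is a diaryl ether whose oxygen bridge joins C2 of ring A to C1' of ring B, with a free hydroxyl ortho to the bridge on each ring (C1 and C2'). It has no stereocentre, so nothing has to be controlled in space; every difficulty is one of position. Ring B is benign: C3' and C5' lie ortho and para to the C2' hydroxyl, where a phenol takes bromine unaided. Ring A is the problem: seen from the C1 hydroxyl its bromines at C3, C4 and C5 are meta, para and meta, while C6, the position that hydroxyl would brominate first, must stay C–H. Seen from the C2 oxygen the same bromines are ortho, meta and para and could be placed by substitution, but the ether would then have to be forged at an oxygen flanked by bromine and alkoxy on an electron-poor ring, a poor case for any O-arylation. Five aryl bromides rule out hydrogenolysis, dissolving metals, alkyllithiums and zerovalent palladium once they are in place, and the electron-rich bis-phenol will not bear excess bromine or strong oxidants. The way round is the make-up of ring A itself: C3–C4–C5–C6 carry Br, Br, Br, H, a diene-sized block, and C1–C2 carry the two oxygens, an alkyne-sized block, so the ring can be assembled with every substituent already on it.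

## Retrosynthesis

The C1–O bond of 21 is cut first, back to the C1–B bond of pinacol boronate 19 (aryl borate 20 lies between them and hydrolyses in the flask). The neighbouring choice, an oxygen at C1 carried through the end game, would either leave a free phenol that sends bromine to C6 or cost a sulfonate put on and taken off. Boron is electronically mute towards C6 and leaves as the hydroxyl. 19 is no simpler in skeleton, but the one dangerous directing group of ring A has become a spectator. The forward step needs a peroxide mild enough for a pentabromo bis-aryl ether and fast enough to beat base-induced protodeboronation.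

The C3'–Br and C5'–Br bonds of 19 are cut next, giving phenol 17 (monobromide 18 on the way). These are the only C–Br bonds in the molecule that electrophilic bromination sets without help. Ring A of 17, with three bromines, a boryl group and no free donor, cannot compete. Ring B of 17 is bromine-free, which the organolithium chemistry further back also requires. The forward step must deliver two equivalents of bromine without ipso attack at the C–B bond.

The C2' hydroxyl of 17 is masked as the benzyl ether 16 (O–CH2Ph bond). A methyl ether would have to be cut with a boron trihalide, which strips the diol from a boronic ester. Hydrogenolysis is closed by the aryl bromides. A benzyl ether falls to acid with a cation scavenger, which an arylboronic pinacol ester on a deactivated ring should tolerate. The benzyl group costs no step, since the phenol that carries it, 6, is an article of commerce.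

Ring A of 16 is cut at C2–C3 and C1–C6, giving 2,3,4-tribromothiophene 1,1-dioxide 5 and the aryloxyalkynylboronate 14; the bridged sulfone 15 connects them. Cutting the ether C2–O instead would demand a 1,2-dioxygenated 3,4,5-tribromoarene and a hindered O-arylation. Cutting the ring A C–Br bonds runs against the directing effects described above. The cycloaddition cut removes both problems: the diene delivers Br, Br, Br and H, the alkyne delivers the aryloxy group and the boron. The simplification is large, a hexasubstituted benzene becoming a four-carbon and a two-carbon piece. The forward reaction must (a) join the boron-bearing carbon to the CH terminus of 5, (b) run faster than self-dimerisation of 5, and (c) expel the sulfonyl bridge of 15.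

Alkyne 14 is cut at C(sp)–B to lithium acetylide 12 and isopropoxy pinacolborane 10 (via borate 13). 12 is traced through chloroalkyne 11 to the dichlorovinyl ether 9, itself cut at C(sp2)–O to phenol 6 and trichloroethylene 7 (via dichloroacetylene 8). An aryl ynol ether is preferred to an alkyl one because it has no retro-ene path to a ketene on heating. These steps use an alkyllithium, which is why ring B stays bromine-free until after the key step.

Dioxide 5 is cut at its two S–O bonds to 2,3,4-tribromothiophene 3 (sulfoxide 4 on the way). 3 is cut at C5–H to tetrabromothiophene 1 through the 2-lithio species 2. A cheap perbromo heterocycle thus fixes all three bromines and the C6 hydrogen of ring A. The forward steps need selective α bromine–lithium exchange and S-oxidation of a deactivated thiophene.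

## Roads not taken

Alternative 1: The four C–Br bonds at C3, C5, C3' and C5' are cut together and C4–Br is traced to an amino group, which leads back to the bromine-free ether 2-(5-amino-2-methoxyphenoxy)phenol A1. In the forward key step four equivalents of an ammonium tribromide would brominate A1 ortho to the amine on ring A and ortho and para to the hydroxyl on ring B, giving 2-(3-amino-2,4-dibromo-6-methoxyphenoxy)-4,6-dibromophenol A2. Sandmeyer bromination of the amino group of A2 and cleavage of its methyl ether would finish. The merits are plain: every reaction type is routine, the reagents are cheap, and four halogens arrive in one operation. The weak points lie on ring A of A1. There C6 is ortho to the methoxy group and stays open, while C3, which must be brominated, is wedged between the amine and the ether oxygen, so the reagent has to be pushed hardest where over-bromination at C6 is closest. An aminophenol such as A1 is also oxidisable by tribromide, and the diazonium ion derived from A2 must be handled beside a free phenol. In step count and in familiarity this road is at least the equal of the chosen plan and probably shorter. The chosen plan sets certainty of position against it: the C6 hydrogen and the three contiguous bromines are placed by connectivity, not by relative rates, and the only electrophilic bromination falls on ring B.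

Alternative 2: Ring A is opened at C2–C3 and C5–C6, giving 1-(3,5-dibromo-2-methoxyphenoxy)propan-2-one A3 and sodium nitromalonaldehyde A4. In the forward key step A3 and A4 would undergo two aldol condensations in aqueous base and close ring A as 2-(3,5-dibromo-2-methoxyphenoxy)-4-nitrophenol A5. Ring B of A3 carries its bromines from the outset, so no late bromination of ring B is needed; in that respect this road is better than the chosen plan, and its chemistry is aqueous and free of organometallics. Its weakness is that the ring being built carries none of its three bromines. A5 has hydrogen at C3, C5 and C6, so the bromines must still come by nitro reduction (sparing two aryl bromides), amine-directed dibromination and a Sandmeyer reaction. C6 of A5 is ortho to a free C1 hydroxyl and more exposed than in alternative 1. A4 is a shock-sensitive salt. The 2-aryloxy-4-nitrophenol pattern is also reachable by plain substitution chemistry, so the ring synthesis buys little. This is the longest of the four roads and leaves the real problem of ring A unsolved. The chosen plan needs sensitive boron and sulfone partners that this road avoids, but it builds ring A complete.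

Alternative 3: Ring B is cut at C1'–C6' and C2'–C3', giving 3,5-dibromo-2H-pyran-2-one A6 and the aryloxy ketene bis(trimethylsilyl) acetal A7, ArO–CH=C(OSiMe3)2 with Ar = 2,3,4-tribromo-6-methoxyphenyl. In the forward key step A6 and A7 would undergo Diels–Alder addition, followed by decarboxylation and elimination of one silyloxy group, to give 2,4-dibromo-6-(2,3,4-tribromo-6-methoxyphenoxy)phenol A8. Compound A8 is one ether cleavage from the target. The merits are real. The ring A fragment 2,3,4-tribromo-6-methoxyphenol A9 is the expected product of threefold bromination of 2-methoxyphenol A10, since its free hydroxyl, the future bridge oxygen, directs ortho and para and the methoxy group directs para. The hindered oxygen of A9 is then alkylated, which is easy, not arylated. The polar match, the nucleophilic aryloxy-bearing carbon of A7 joining C6 of A6, gives the right regiochemistry. On paper this is the shortest road, about five steps, and in step economy it is better than the chosen plan. The weak points are these. Making A7 needs double deprotonation and silylation by a strong amide base next to a polybromoarene that still has a ring hydrogen beside bromine, which invites halogen migration. The cycloaddition of A6 with an α-aryloxy ketene acetal is no better precedented than the chosen key step, and conjugate addition with ring opening competes. The third bromination of A10 must stop short of the tetrabromide. The ring-forming step is also spent on ring B, whose pattern is the trivial one. The chosen plan is longer by about three steps. Against that, it relies on no regioselective bromination for ring A, exposes no polybromoarene to strong base, and has a neutral thermal key step whose only by-product is sulfur dioxide.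

Key step: step 5

Assumption: dioxide 5 and alkynylboronate 14 are treated as isolable but short-lived and are each used within hours of preparation; sulfoxide 4 and bridged sulfone 15 are racemic, transient species.

## Route

Step 1
Reactants: 1 tetrabromothiophene
Product: 3 2,3,4-tribromothiophene, via thienyllithium 2 (not isolated)
Conditions: n-BuLi (1.0 equiv), THF, −78 °C; then H2O, −78 °C to rt
Reagents that add atoms: none
Why: Bromine–lithium exchange on a perbromothiophene is fastest at an α-position, so one equivalent of n-BuLi at low temperature should give the 2-lithio species 2 and protonation should deliver 3; this selective α-exchange and quench is standard halothiophene chemistry.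

Step 2
Reactants: 3 2,3,4-tribromothiophene
Product: 5 2,3,4-tribromothiophene 1,1-dioxide, via sulfoxide 4 (not isolated)
Conditions: (CF3CO)2O, 50% aq. H2O2, CH2Cl2, 0 °C to rt
Reagents that add atoms: peroxytrifluoroacetic acid, OOC(=O)C(F)(F)F (formed in the flask from trifluoroacetic anhydride, O=C(OC(=O)C(F)(F)F)C(F)(F)F, and hydrogen peroxide, OO)
Why: Electrophilic S-oxidation by peroxytrifluoroacetic acid is the established way to the 1,1-dioxides of halogen-deactivated thiophenes; sulfoxide 4 has lost the aromatic stabilisation and should be oxidised on faster than 3. The C2 bromine and low temperature should slow the self-dimerisation typical of α-unsubstituted thiophene dioxides.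

Step 3
Reactants: 6 2-(benzyloxy)phenol; 7 trichloroethylene
Product: 9 1-(benzyloxy)-2-{[(E)-1,2-dichloroethenyl]oxy}benzene, via dichloroacetylene 8 (not isolated)
Conditions: K2CO3, DMF, 70 °C
Reagents that add atoms: none
Why: K2CO3 dehydrochlorinates trichloroethylene to dichloroacetylene 8, to which the phenoxide adds in anti fashion to give the (E)-1,2-dichlorovinyl ether; this is the standard entry to aryl ynol ethers and leaves the benzyl ether untouched.

Step 4
Reactants: 9 1-(benzyloxy)-2-{[(E)-1,2-dichloroethenyl]oxy}benzene; 10 2-isopropoxy-4,4,5,5-tetramethyl-1,3,2-dioxaborolane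
Product: 14 2-{[2-(benzyloxy)phenoxy]ethynyl}-4,4,5,5-tetramethyl-1,3,2-dioxaborolane, via chloroalkyne 11 (not isolated), via lithium acetylide 12 (not isolated), via lithium borate 13 (not isolated)
Conditions: n-BuLi (2.1 equiv), THF, −78 to −40 °C; 10, −78 °C; HCl·Et2O (1.0 equiv), −78 °C to rt; filtration under N2
Reagents that add atoms: none
Why: n-BuLi eliminates HCl to chloroalkyne 11 and then exchanges chlorine for lithium to give acetylide 12, the usual dichlorovinyl ether route to metallated ynol ethers. Addition to the alkoxyborolane gives borate 13, and one equivalent of anhydrous HCl at −78 °C releases the alkynylboronic ester, the standard alkynyllithium–alkoxyborolane protocol.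

Step 5
Reactants: 5 2,3,4-tribromothiophene 1,1-dioxide; 14 2-{[2-(benzyloxy)phenoxy]ethynyl}-4,4,5,5-tetramethyl-1,3,2-dioxaborolane
Product: 16 2-{2-[2-(benzyloxy)phenoxy]-3,4,5-tribromophenyl}-4,4,5,5-tetramethyl-1,3,2-dioxaborolane, via bridged sulfone 15 (not isolated)
Conditions: 14 (1.5 equiv), PhMe, 80 °C, slow addition of 5, N2 sweep
Reagents that add atoms: none
Why: The electron-poor diene 5 (LUMO lowered by the sulfonyl group and three bromines) and the oxygen-activated alkyne 14 should combine in an inverse-electron-demand (4+2) cycloaddition to the bridged sulfone 15, which loses SO2 in a cheletropic step driven by aromatisation. The closest known reaction type is the benzannulation of halogenated thiophene 1,1-dioxides with alkynes, together with the cycloadditions of alkynylboronic esters with 2-pyrones and cyclopentadienones. Ring A closes as a six-membered carbocycle by an intermolecular cycloaddition that forms C2–C3 and C1–C6 at once, followed by extrusion of the one-atom sulfur bridge. No stereocentre is created that survives, since the two bridgehead centres of 15 vanish with the SO2. The step needs regioselectivity, the boron-bearing carbon joining the CH terminus (C5 of 5): that carbon, β to oxygen, is the nucleophilic end of the ynol ether and should lead bond formation to the unhindered CH terminus. The developing negative charge then rests on C2 of the diene, where the sulfonyl group and bromine both stabilise it, and the bulky dioxaborolane avoids the C–Br terminus. The step also needs cross-cycloaddition to outrun self-dimerisation of 5, which slow addition of 5 to excess 14 and the C2 bromine should secure. The regiochemical sense is a prediction, not established precedent.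

Step 6
Reactants: 16 2-{2-[2-(benzyloxy)phenoxy]-3,4,5-tribromophenyl}-4,4,5,5-tetramethyl-1,3,2-dioxaborolane
Product: 17 2-[2,3,4-tribromo-6-(4,4,5,5-tetramethyl-1,3,2-dioxaborolan-2-yl)phenoxy]phenol
Conditions: CF3CO2H, C6HMe5 (5 equiv), CH2Cl2, rt
Reagents that add atoms: none
Why: Acidolysis of an aryl benzyl ether, with Friedel–Crafts capture of the benzyl cation by pentamethylbenzene, is a known substitute for hydrogenolysis, which the aryl bromides forbid. An arylboronic pinacol ester on a bromine-deactivated ring should tolerate trifluoroacetic acid, as such esters do in routine acidic deprotections.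

Step 7
Reactants: 17 2-[2,3,4-tribromo-6-(4,4,5,5-tetramethyl-1,3,2-dioxaborolan-2-yl)phenoxy]phenol
Product: 19 2,4-dibromo-6-[2,3,4-tribromo-6-(4,4,5,5-tetramethyl-1,3,2-dioxaborolan-2-yl)phenoxy]phenol, via monobromide 18 (not isolated)
Conditions: Br2 (2.05 equiv), CH2Cl2, 0 °C
Reagents that add atoms: bromine, BrBr
Why: Electrophilic aromatic bromination under control of the free ring B hydroxyl should go para first (C5', giving 18) and then ortho (C3'). Ring A carries three bromines and a boryl group and no donor directed at C6, so it should stay inert, and a C–B bond on so electron-poor a ring resists ipso-bromination.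

Step 8
Reactants: 19 2,4-dibromo-6-[2,3,4-tribromo-6-(4,4,5,5-tetramethyl-1,3,2-dioxaborolan-2-yl)phenoxy]phenol
Product: 21 3,4,5-tribromo-2-(3,5-dibromo-2-hydroxyphenoxy)phenol, via aryl borate 20 (not isolated)
Conditions: NaBO3·4H2O (3 equiv), THF/H2O, rt; then dilute HCl
Reagents that add atoms: sodium perborate tetrahydrate (NaBO3·4H2O), [Na+].[Na+].O[B-]1(O)OO[B-](O)(O)OO1
Why: Peroxide adds to boron, the aryl group migrates from boron to oxygen to give borate 20, and hydrolysis frees the phenol, the standard oxidation of arylboronic esters. The mildly basic perborate should outpace protodeboronation and leaves aryl bromides and the diaryl ether untouched.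

## Compound list

1 | tetrabromothiophene | Brc1sc(Br)c(Br)c1Br | starting material
2 | (3,4,5-tribromothiophen-2-yl)lithium | [Li]c1sc(Br)c(Br)c1Br | intermediate (not isolated)
3 | 2,3,4-tribromothiophene | Brc1scc(Br)c1Br | intermediate
4 | 2,3,4-tribromothiophene 1-oxide (racemic at sulfur) | O=S1C=C(Br)C(Br)=C1Br | intermediate (not isolated)
5 | 2,3,4-tribromothiophene 1,1-dioxide | O=S1(=O)C=C(Br)C(Br)=C1Br | intermediate
6 | 2-(benzyloxy)phenol | Oc1ccccc1OCc1ccccc1 | starting material
7 | trichloroethylene | ClC=C(Cl)Cl | starting material
8 | dichloroacetylene | ClC#CCl | intermediate (not isolated)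
9 | 1-(benzyloxy)-2-{[(E)-1,2-dichloroethenyl]oxy}benzene | Cl/C=C(/Cl)Oc1ccccc1OCc1ccccc1 | intermediate
10 | 2-isopropoxy-4,4,5,5-tetramethyl-1,3,2-dioxaborolane | CC(C)OB1OC(C)(C)C(C)(C)O1 | starting material
11 | 1-(benzyloxy)-2-[(chloroethynyl)oxy]benzene | ClC#COc1ccccc1OCc1ccccc1 | intermediate (not isolated)
12 | {[2-(benzyloxy)phenoxy]ethynyl}lithium | [Li]C#COc1ccccc1OCc1ccccc1 | intermediate (not isolated)
13 | lithium 2-{[2-(benzyloxy)phenoxy]ethynyl}-2-isopropoxy-4,4,5,5-tetramethyl-1,3,2-dioxaborolan-2-uide | [Li+].CC(C)O[B-]1(C#COc2ccccc2OCc2ccccc2)OC(C)(C)C(C)(C)O1 | intermediate (not isolated)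
14 | 2-{[2-(benzyloxy)phenoxy]ethynyl}-4,4,5,5-tetramethyl-1,3,2-dioxaborolane | CC1(C)OB(C#COc2ccccc2OCc2ccccc2)OC1(C)C | intermediate
15 | 6-[2-(benzyloxy)phenoxy]-1,2,3-tribromo-5-(4,4,5,5-tetramethyl-1,3,2-dioxaborolan-2-yl)-7-thiabicyclo[2.2.1]hepta-2,5-diene 7,7-dioxide (racemic; bridgeheads fixed by the bicycle) | O=S1(=O)C2(Br)C(Br)=C(Br)C1C(B1OC(C)(C)C(C)(C)O1)=C2Oc1ccccc1OCc1ccccc1 | intermediate (not isolated)
16 | 2-{2-[2-(benzyloxy)phenoxy]-3,4,5-tribromophenyl}-4,4,5,5-tetramethyl-1,3,2-dioxaborolane | CC1(C)OB(c2cc(Br)c(Br)c(Br)c2Oc2ccccc2OCc2ccccc2)OC1(C)C | intermediate
17 | 2-[2,3,4-tribromo-6-(4,4,5,5-tetramethyl-1,3,2-dioxaborolan-2-yl)phenoxy]phenol | CC1(C)OB(c2cc(Br)c(Br)c(Br)c2Oc2ccccc2O)OC1(C)C | intermediate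
18 | 4-bromo-2-[2,3,4-tribromo-6-(4,4,5,5-tetramethyl-1,3,2-dioxaborolan-2-yl)phenoxy]phenol | CC1(C)OB(c2cc(Br)c(Br)c(Br)c2Oc2cc(Br)ccc2O)OC1(C)C | intermediate (not isolated)
19 | 2,4-dibromo-6-[2,3,4-tribromo-6-(4,4,5,5-tetramethyl-1,3,2-dioxaborolan-2-yl)phenoxy]phenol | CC1(C)OB(c2cc(Br)c(Br)c(Br)c2Oc2cc(Br)cc(Br)c2O)OC1(C)C | intermediate
20 | 2-[3,4,5-tribromo-2-(3,5-dibromo-2-hydroxyphenoxy)phenoxy]-4,4,5,5-tetramethyl-1,3,2-dioxaborolane | CC1(C)OB(Oc2cc(Br)c(Br)c(Br)c2Oc2cc(Br)cc(Br)c2O)OC1(C)C | intermediate (not isolated)
21 | 3,4,5-tribromo-2-(3,5-dibromo-2-hydroxyphenoxy)phenol | Oc1cc(Br)c(Br)c(Br)c1Oc1cc(Br)cc(Br)c1O | target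

## Step count and risks

Total: 8 steps. Longest linear sequence: 6 steps (steps 3, 4, 5, 6, 7, 8; the thiophene branch, steps 1, 2, 5, 6, 7, 8, is equally long).

Least certain steps:

**Step 5 (key step).** Boron is a π-acceptor on the very carbon that must lead bond formation, so the cycloaddition may be slow. Self-dimerisation of the diene, hydrolytic loss of boron from the alkyne (moisture plus SO2 at 80 °C) or a stepwise (2+2) addition could then take over, and regiocontrol could erode.

Fallback: boron is brought in only after the ring is made. From 9, n-BuLi and then Me3SiCl give {[2-(benzyloxy)phenoxy]ethynyl}trimethylsilane F1, a hydrolytically inert silyl ynol ether in which silicon raises the nucleophilicity of the leading carbon and supports the same polarisation. Cycloaddition with 5 and loss of SO2 give {2-[2-(benzyloxy)phenoxy]-3,4,5-tribromophenyl}trimethylsilane F2. BBr3 then replaces silicon by boron at C1 (ipso-borodesilylation) and cleaves the benzyl ether in the same flask, and esterification with pinacol returns the material to the route at 17.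

**Step 4.** Release of the boronic ester from borate 13 is the delicate point. The acid may add across the electron-rich triple bond (hydration on work-up) or cleave the B–C(sp) bond, and either shows as loss of alkyne.

Fallback: the borate and the acid are avoided. From 9, acetylide 12 is made as before and treated with ClB(NMe2)2 to give the neutral {[2-(benzyloxy)phenoxy]ethynyl}bis(dimethylamino)borane F3, from which LiCl is filtered. Exchange of the two amino groups for pinacol, with loss of dimethylamine, returns to the route at 14.

**Step 6.** The benzyl cation may alkylate the electron-rich ring B of the freed phenol before the scavenger captures it, and long exposure to acid may hydrolyse the boronic ester.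

Fallback: boron is cashed in before the ether is opened. From 16, NaBO3·4H2O gives 2-[2-(benzyloxy)phenoxy]-3,4,5-tribromophenol F4. MsCl and Et3N give 2-[2-(benzyloxy)phenoxy]-3,4,5-tribromophenyl methanesulfonate F5, in which the sulfonate deactivates C6. BCl3 with C6HMe5 at −78 °C, usable now that no boronic ester is present, gives 3,4,5-tribromo-2-(2-hydroxyphenoxy)phenyl methanesulfonate F6. Two equivalents of Br2 give 3,4,5-tribromo-2-(3,5-dibromo-2-hydroxyphenoxy)phenyl methanesulfonate F7, and NaOH in aqueous MeOH removes the sulfonate, returning to the route at 21.

**Step 7.** Bromine may attack the boron-bearing carbon (ipso-bromodeboronation), most plausibly if the neighbouring phenol coordinates to boron and makes it borate-like.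

Fallback: the order of the last two steps is reversed. From 17, NaBO3·4H2O gives 3,4,5-tribromo-2-(2-hydroxyphenoxy)phenol F8. Two equivalents of Br2, dosed exactly at low temperature, then brominate ring B, relying on the deactivation of ring A by its three bromines to keep C6 free, and the route is rejoined at 21.

## Further compounds

F1 | step 5 | {[2-(benzyloxy)phenoxy]ethynyl}trimethylsilane | C[Si](C)(C)C#COc1ccccc1OCc1ccccc1
F2 | step 5 | {2-[2-(benzyloxy)phenoxy]-3,4,5-tribromophenyl}trimethylsilane | C[Si](C)(C)c1cc(Br)c(Br)c(Br)c1Oc1ccccc1OCc1ccccc1
F3 | step 4 | {[2-(benzyloxy)phenoxy]ethynyl}bis(dimethylamino)borane | CN(C)B(C#COc1ccccc1OCc1ccccc1)N(C)C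
F4 | step 6 | 2-[2-(benzyloxy)phenoxy]-3,4,5-tribromophenol | Oc1cc(Br)c(Br)c(Br)c1Oc1ccccc1OCc1ccccc1
F5 | step 6 | 2-[2-(benzyloxy)phenoxy]-3,4,5-tribromophenyl methanesulfonate | CS(=O)(=O)Oc1cc(Br)c(Br)c(Br)c1Oc1ccccc1OCc1ccccc1
F6 | step 6 | 3,4,5-tribromo-2-(2-hydroxyphenoxy)phenyl methanesulfonate | CS(=O)(=O)Oc1cc(Br)c(Br)c(Br)c1Oc1ccccc1O
F7 | step 6 | 3,4,5-tribromo-2-(3,5-dibromo-2-hydroxyphenoxy)phenyl methanesulfonate | CS(=O)(=O)Oc1cc(Br)c(Br)c(Br)c1Oc1cc(Br)cc(Br)c1O
F8 | step 7 | 3,4,5-tribromo-2-(2-hydroxyphenoxy)phenol | Oc1ccccc1Oc1c(O)cc(Br)c(Br)c1Br
A1 | alternative 1 | 2-(5-amino-2-methoxyphenoxy)phenol | COc1ccc(N)cc1Oc1ccccc1O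
A2 | alternative 1 | 2-(3-amino-2,4-dibromo-6-methoxyphenoxy)-4,6-dibromophenol | COc1cc(Br)c(N)c(Br)c1Oc1cc(Br)cc(Br)c1O
A3 | alternative 2 | 1-(3,5-dibromo-2-methoxyphenoxy)propan-2-one | CC(=O)COc1cc(Br)cc(Br)c1OC
A4 | alternative 2 | sodium nitromalonaldehyde | [Na+].O=C[C-](C=O)[N+](=O)[O-]
A5 | alternative 2 | 2-(3,5-dibromo-2-methoxyphenoxy)-4-nitrophenol | COc1c(Br)cc(Br)cc1Oc1cc(ccc1O)[N+](=O)[O-]
A6 | alternative 3 | 3,5-dibromo-2H-pyran-2-one | O=C1OC=C(Br)C=C1Br
A7 | alternative 3 | [2-(2,3,4-tribromo-6-methoxyphenoxy)ethene-1,1-diyl]bis(oxy)bis(trimethylsilane) | COc1cc(Br)c(Br)c(Br)c1OC=C(O[Si](C)(C)C)O[Si](C)(C)C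
A8 | alternative 3 | 2,4-dibromo-6-(2,3,4-tribromo-6-methoxyphenoxy)phenol | COc1cc(Br)c(Br)c(Br)c1Oc1cc(Br)cc(Br)c1O
A9 | alternative 3 | 2,3,4-tribromo-6-methoxyphenol | COc1cc(Br)c(Br)c(Br)c1O
A10 | alternative 3 | 2-methoxyphenol | COc1ccccc1O
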